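## Retrosynthetic overview

Ring numbering of the target: C1 = C=O, C2 = C–CH2OH, C3 = =CH, C4 = CH–O-angeloyl, C5 = CH–iPr, C6 = CH–O-epoxyangeloyl.

1. The last bonds made are C2–CH2OH (Stille hydroxymethylation of a 2-bromoenone), the C4 ester (angelic acid) and the C6 ester ((2R,3R)-epoxyangelic acid, from Sharpless epoxidation of angelyl alcohol).
2. The carbocycle C1–C6 comes from a one-carbon ring expansion. C2 is delivered as :CBr2 to the C=C bond of a cyclopentene (ring atoms C1, C3, C4, C5, C6), and the 6,6-dibromobicyclo[3.1.0]hexane opens to a 2-bromocyclohexenyl cation.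
3. The enabling feature is the allyl triad C1–C2–C3. Its central atom C2 bears no heteroatom, and it is flanked by the oxygenated carbons C6 and C4 with C5–iPr between them. Deleting C2 leaves 2-isopropylcyclopent-4-ene-1,3-diol. The C6 ester oxygen sits next to C1, so it can deliver the C1 oxygen and decide which allyl terminus is oxygenated.
4. The cyclopentene comes from Piancatelli dearomatisation of a furyl carbinol (furfural + i-PrMgCl) and a hydroxyl-directed reduction to the trans-diol. One lipase acetylation then sets the absolute configuration and turns C5 into a stereocentre.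
5. Order of ring formation: furan → cyclopentenone → (cyclopropane) → cyclohexene. The oxirane of the side chain is made separately.

Key step: step 6

Assumption: the lipase follows Kazlauskas' rule with the isopropyl-bearing ring carbon as the large group. On that basis the (1R,3R)-diol is the enantiomer that is acetylated, at its less hindered hydroxyl (trans to isopropyl).

## Route

Step 1
Reactants: 1 furfural; 2 isopropylmagnesium chloride
Product: 3 1-(furan-2-yl)-2-methylpropan-1-ol (racemic)
Conditions: THF, 0 °C; then sat. aq. NH4Cl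
Reagents that add atoms: none
Why: Grignard addition to a non-enolisable heteroaryl aldehyde; the carbinol centre may be racemic because step 2 erases it.

Step 2
Reactants: 3 1-(furan-2-yl)-2-methylpropan-1-ol
Product: 4 rac-trans-4-hydroxy-5-isopropylcyclopent-2-en-1-one
Conditions: Dy(OTf)3 (10 mol %), t-BuOH–H2O 5:1, 80 °C
Reagents that add atoms: water, O
Why: Piancatelli rearrangement, in which ionisation of the carbinol, attack of water at furan C5, ring opening and conrotatory 4π-electrocyclisation of the out,out-pentadienyl cation dearomatise the furan and place OH and isopropyl trans.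

Step 3
Reactants: 4 rac-trans-4-hydroxy-5-isopropylcyclopent-2-en-1-one
Product: 5 rac-trans-2-isopropylcyclopent-4-ene-1,3-diol (one OH cis and one OH trans to isopropyl; C2 is not a stereocentre here)
Conditions: Me4NBH(OAc)3, MeCN–AcOH 1:1, −30 °C
Reagents that add atoms: none
Why: Evans–Saksena hydroxyl-directed reduction, in which boron binds the C4–OH and delivers hydride to the ketone from that face, which is also the face anti to isopropyl, so 1,2-reduction to the 1,3-anti (trans) diol should result.

Step 4
Reactants: 5 rac-trans-2-isopropylcyclopent-4-ene-1,3-diol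
Product: 6 (1R,4R,5R)-4-hydroxy-5-isopropylcyclopent-2-en-1-yl acetate (OAc trans, OH cis to isopropyl)
Conditions: Burkholderia cepacia lipase (immobilised), vinyl acetate, MTBE, 30 °C, stopped near half conversion
Reagents that add atoms: vinyl acetate, C=COC(C)=O
Why: Lipase-catalysed kinetic resolution by irreversible transesterification, in which both carbinol centres of the (1R,3R)-diol have the fast-reacting configuration and the less hindered one (trans to isopropyl) should be acylated, so one catalytic event fixes the absolute configuration and, by breaking the pseudo-C2 symmetry, makes the isopropyl carbon the third stereocentre.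

Step 5
Reactants: 6 (1R,4R,5R)-4-hydroxy-5-isopropylcyclopent-2-en-1-yl acetate
Product: 7 (1R,4R,5S)-4-(tert-butyldimethylsilyloxy)-5-isopropylcyclopent-2-en-1-yl acetate
Conditions: TBSOTf, 2,6-lutidine, CH2Cl2, −78 → 0 °C
Reagents that add atoms: tert-butyldimethylsilyl triflate, CC(C)(C)[Si](C)(C)OS(=O)(=O)C(F)(F)F
Why: Silylation of the hindered allylic hydroxyl with a silyl triflate and a non-nucleophilic base puts a bulky, non-participating group next to the alkene carbon that must not be oxygenated in step 6.

Step 6
Reactants: 7 (1R,4R,5S)-4-(tert-butyldimethylsilyloxy)-5-isopropylcyclopent-2-en-1-yl acetate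
Product: 10 (1S,4S,5S,6S)-2-bromo-4-(tert-butyldimethylsilyloxy)-6-hydroxy-5-isopropylcyclohex-2-en-1-yl acetate, via dibromocyclopropane 8 (not isolated), via dioxolanylium triflate 9 (not isolated)
Conditions: PhHgCBr3, PhH, 80 °C; cool, filter off PhHgBr; AgOTf, 2,6-di-tert-butyl-4-methylpyridine, PhH–ClCH2CH2Cl, 50 °C, dark; then H2O–THF, 0 °C
Reagents that add atoms: phenyl(tribromomethyl)mercury, BrC(Br)(Br)[Hg]c1ccccc1; water, O
Why: Thermolysis of the Seyferth reagent releases :CBr2 under neutral conditions that spare the acetate, and the carbene should add in a concerted syn fashion to the only C=C bond from the face anti to OTBS and isopropyl to give 8. Ag(I) then removes the endo bromide while the bond shared by the three- and five-membered rings opens in a disrotatory 2π-electrocyclic process (Woodward–Hoffmann–DePuy rule), so the five-membered ring becomes a six-membered 2-bromocyclohex-2-enyl cation; the closest known reaction type is the silver-promoted ring expansion of ring-fused gem-dibromocyclopropanes with capture of the π-allyl cation by a tethered O- or N-nucleophile, joined here to Woodward–Prévost acyloxonium chemistry. The carbocycle is thus formed by ring enlargement (bond cleavage, no new σ-bond), and the transient 1,3-dioxolan-2-ylium ring of 9 closes 5-exo-trig by attack of the acetate carbonyl oxygen on the adjacent allyl terminus. The one new stereocentre that remains, the allylic C–O carbon, is set cis to the neighbouring oxygen by the geometry of the cis-fused five-membered ring, water attacks 9 at the acyloxonium carbon, and the ortho-acid should collapse kinetically to the pseudo-axial allylic acetate and the equatorial alcohol; an acetyl shift between the two cis oxygens would be harmless, since step 7 removes the acetyl group and step 8 erases this centre. The selectivity needed is the choice between the two allyl termini, and the substrate secures it with a participating ester next to one terminus, a non-participating silyl ether next to the other, and only a non-nucleophilic counter-ion and a hindered base in solution until water is added. The three earlier stereocentres are not touched, and the operation delivers the ring size, the C2=C3 double bond in its final place, the C1 oxygen and a C2–Br handle for the hydroxymethyl group.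

Step 7
Reactants: 10 (1S,4S,5S,6S)-2-bromo-4-(tert-butyldimethylsilyloxy)-6-hydroxy-5-isopropylcyclohex-2-en-1-yl acetate
Product: 11 (1S,2S,5S,6S)-3-bromo-5-(tert-butyldimethylsilyloxy)-6-isopropylcyclohex-3-ene-1,2-diol
Conditions: K2CO3 (cat.), MeOH, 0 °C → rt
Reagents that add atoms: none
Why: Base-catalysed (Zemplén-type) transesterification removes the acetyl group from whichever of the two cis oxygens bears it, while the silyl ether and the vinyl bromide are inert.

Step 8
Reactants: 11 (1S,2S,5S,6S)-3-bromo-5-(tert-butyldimethylsilyloxy)-6-isopropylcyclohex-3-ene-1,2-diol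
Product: 12 (4S,5S,6S)-2-bromo-4-(tert-butyldimethylsilyloxy)-6-hydroxy-5-isopropylcyclohex-2-en-1-one
Conditions: activated MnO2 (excess), CH2Cl2, rt
Reagents that add atoms: none
Why: Chemoselective MnO2 oxidation of the allylic hydroxyl beside the saturated one should give the conjugated α'-hydroxy enone, which erases the temporary carbinol centre and leaves C6–OH in its preferred equatorial orientation trans to isopropyl.

Step 9
Reactants: 13 angelic acid [(Z)-2-methylbut-2-enoic acid]
Product: 14 (Z)-2-methylbut-2-en-1-ol
Conditions: LiAlH4, Et2O, 0 °C → rt; then H2O, aq. NaOH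
Reagents that add atoms: none
Why: Aluminium hydride reduction of the carboxylic acid, which does not touch the trisubstituted alkene of the carboxylate, so the Z geometry is retained.

Step 10
Reactants: 14 (Z)-2-methylbut-2-en-1-ol
Product: 15 [(2S,3R)-2,3-dimethyloxiran-2-yl]methanol
Conditions: Ti(Oi-Pr)4 (10 mol %), L-(+)-DIPT (12 mol %), t-BuOOH (decane), 4 Å MS, CH2Cl2, −20 °C
Reagents that add atoms: tert-butyl hydroperoxide, CC(C)(C)OO
Why: Sharpless asymmetric epoxidation, in which the L-(+)-tartrate catalyst attacks the face of Z-configured allylic alcohols that leads to the (2S,3R)-epoxy alcohol and syn addition keeps the C3-methyl cis to CH2OH, so both oxirane centres are set in one catalytic event.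

Step 11
Reactants: 15 [(2S,3R)-2,3-dimethyloxiran-2-yl]methanol
Product: 16 (2R,3R)-2,3-dimethyloxirane-2-carboxylic acid (epoxyangelic acid)
Conditions: TEMPO (20 mol %), PhI(OAc)2 (2.2 equiv), MeCN–H2O 1:1, rt
Reagents that add atoms: water, O
Why: TEMPO/PhI(OAc)2 oxidation of the primary alcohol through the aldehyde hydrate to the acid runs under near-neutral conditions that leave the epoxide and both its stereocentres intact (the C2 descriptor changes only through CIP priorities).

Step 12
Reactants: 12 (4S,5S,6S)-2-bromo-4-(tert-butyldimethylsilyloxy)-6-hydroxy-5-isopropylcyclohex-2-en-1-one; 16 (2R,3R)-2,3-dimethyloxirane-2-carboxylic acid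
Product: 17 (1S,5S,6S)-3-bromo-5-(tert-butyldimethylsilyloxy)-6-isopropyl-2-oxocyclohex-3-en-1-yl (2R,3R)-2,3-dimethyloxirane-2-carboxylate
Conditions: DCC, DMAP (10 mol %), CH2Cl2, 0 °C → rt
Reagents that add atoms: none
Why: Steglich esterification of the only free hydroxyl, in which the acid has a quaternary α-carbon and cannot epimerise, the C6–O bond is untouched, and minor diastereomers from incomplete enantiopurity of either partner can be removed by chromatography.

Step 13
Reactants: 17 (1S,5S,6S)-3-bromo-5-(tert-butyldimethylsilyloxy)-6-isopropyl-2-oxocyclohex-3-en-1-yl (2R,3R)-2,3-dimethyloxirane-2-carboxylate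
Product: 18 (1S,5S,6R)-3-bromo-5-hydroxy-6-isopropyl-2-oxocyclohex-3-en-1-yl (2R,3R)-2,3-dimethyloxirane-2-carboxylate
Conditions: HF·pyridine, pyridine, THF, 0 °C → rt
Reagents that add atoms: none
Why: Buffered fluoride desilylation spares the glycidic ester, the α-acyloxy ketone and the vinyl bromide, and it avoids the base-induced acyl shifts and eliminations expected with TBAF.

Step 14
Reactants: 18 (1S,5S,6R)-3-bromo-5-hydroxy-6-isopropyl-2-oxocyclohex-3-en-1-yl (2R,3R)-2,3-dimethyloxirane-2-carboxylate; 13 angelic acid
Product: 20 (1S,5S,6R)-3-bromo-5-[(Z)-2-methylbut-2-enoyloxy]-6-isopropyl-2-oxocyclohex-3-en-1-yl (2R,3R)-2,3-dimethyloxirane-2-carboxylate, via mixed anhydride 19 (not isolated)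
Conditions: 13, 2,4,6-trichlorobenzoyl chloride, Et3N, toluene, rt; then 18, 75 °C (no DMAP)
Reagents that add atoms: none
Why: Yamaguchi-type mixed-anhydride esterification without a nucleophilic catalyst, so no reversible conjugate addition can isomerise the Z-alkene to the tiglate, the shielded trichlorobenzoyl carbonyl steers the hindered pseudo-axial C4–OH to the angeloyl carbonyl, and the C4–O bond (hence the configuration) is retained.

Step 15
Reactants: 20 (1S,5S,6R)-3-bromo-5-[(Z)-2-methylbut-2-enoyloxy]-6-isopropyl-2-oxocyclohex-3-en-1-yl (2R,3R)-2,3-dimethyloxirane-2-carboxylate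
Product: 21 (1S,5R,6R)-3-(hydroxymethyl)-5-[(Z)-2-methylbut-2-enoyloxy]-2-oxo-6-isopropylcyclohex-3-en-1-yl (2R,3R)-2,3-dimethyloxirane-2-carboxylate (target)
Conditions: Bu3SnCH2OH, Pd2(dba)3 (5 mol %), AsPh3 (20 mol %), CuI (10 mol %), degassed NMP, 45 °C
Reagents that add atoms: (tributylstannyl)methanol, CCCC[Sn](CCCC)(CCCC)CO
Why: Stille cross-coupling, in which oxidative addition into the carbonyl-activated C(sp2)–Br bond should outrun ionisation of the allylic angelate with a weakly donating ligand, copper co-catalysis and low temperature, and transfer of the hydroxymethyl group gives the free primary alcohol without a protecting group or any change at a stereocentre.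

## Compound list

1 | furfural | O=Cc1ccco1 | starting material
2 | isopropylmagnesium chloride | CC(C)[Mg]Cl | starting material
3 | 1-(furan-2-yl)-2-methylpropan-1-ol (racemic) | CC(C)C(O)c1ccco1 | intermediate
4 | rac-trans-4-hydroxy-5-isopropylcyclopent-2-en-1-one (racemate; the (4R,5S) enantiomer is drawn) | O=C1C=C[C@@H](O)[C@@H]1C(C)C | intermediate
5 | rac-trans-2-isopropylcyclopent-4-ene-1,3-diol (racemate; the (1R,3R) enantiomer is drawn) | O[C@@H]1C=C[C@@H](O)C1C(C)C | intermediate
6 | (1R,4R,5R)-4-hydroxy-5-isopropylcyclopent-2-en-1-yl acetate | O[C@@H]1C=C[C@@H](OC(C)=O)[C@@H]1C(C)C | intermediate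
7 | (1R,4R,5S)-4-(tert-butyldimethylsilyloxy)-5-isopropylcyclopent-2-en-1-yl acetate | CC(C)(C)[Si](C)(C)O[C@@H]1C=C[C@@H](OC(C)=O)[C@@H]1C(C)C | intermediate
8 | (1R,2S,3S,4S,5S)-6,6-dibromo-4-(tert-butyldimethylsilyloxy)-3-isopropylbicyclo[3.1.0]hexan-2-yl acetate (cyclopropane syn to OAc, anti to OTBS and isopropyl) | CC(C)(C)[Si](C)(C)O[C@@H]1[C@@H]2[C@@H](C2(Br)Br)[C@@H](OC(C)=O)[C@@H]1C(C)C | intermediate
9 | cis-fused 2-methyl-1,3-dioxolan-2-ylium triflate on the 2-bromocyclohexene ring | CC(C)(C)[Si](C)(C)O[C@@H]1C=C(Br)[C@H]2[O+]=C(C)O[C@H]2[C@@H]1C(C)C.[O-]S(=O)(=O)C(F)(F)F | intermediate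
10 | (1S,4S,5S,6S)-2-bromo-4-(tert-butyldimethylsilyloxy)-6-hydroxy-5-isopropylcyclohex-2-en-1-yl acetate | CC(C)(C)[Si](C)(C)O[C@@H]1C=C(Br)[C@@H](OC(C)=O)[C@@H](O)[C@@H]1C(C)C | intermediate
11 | (1S,2S,5S,6S)-3-bromo-5-(tert-butyldimethylsilyloxy)-6-isopropylcyclohex-3-ene-1,2-diol | CC(C)(C)[Si](C)(C)O[C@@H]1C=C(Br)[C@@H](O)[C@@H](O)[C@@H]1C(C)C | intermediate
12 | (4S,5S,6S)-2-bromo-4-(tert-butyldimethylsilyloxy)-6-hydroxy-5-isopropylcyclohex-2-en-1-one | CC(C)(C)[Si](C)(C)O[C@@H]1C=C(Br)C(=O)[C@@H](O)[C@@H]1C(C)C | intermediate
13 | angelic acid | C/C=C(/C)C(=O)O | starting material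
14 | (Z)-2-methylbut-2-en-1-ol | C/C=C(/C)CO | intermediate
15 | [(2S,3R)-2,3-dimethyloxiran-2-yl]methanol | OC[C@]1(C)O[C@@H]1C | intermediate
16 | (2R,3R)-2,3-dimethyloxirane-2-carboxylic acid | OC(=O)[C@]1(C)O[C@@H]1C | intermediate
17 | (1S,5S,6S)-3-bromo-5-(tert-butyldimethylsilyloxy)-6-isopropyl-2-oxocyclohex-3-en-1-yl (2R,3R)-2,3-dimethyloxirane-2-carboxylate | CC(C)(C)[Si](C)(C)O[C@@H]1C=C(Br)C(=O)[C@@H](OC(=O)[C@]2(C)O[C@@H]2C)[C@@H]1C(C)C | intermediate
18 | (1S,5S,6R)-3-bromo-5-hydroxy-6-isopropyl-2-oxocyclohex-3-en-1-yl (2R,3R)-2,3-dimethyloxirane-2-carboxylate | O[C@@H]1C=C(Br)C(=O)[C@@H](OC(=O)[C@]2(C)O[C@@H]2C)[C@@H]1C(C)C | intermediate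
19 | angelic 2,4,6-trichlorobenzoic anhydride | C/C=C(/C)C(=O)OC(=O)c1c(Cl)cc(Cl)cc1Cl | intermediate
20 | (1S,5S,6R)-3-bromo-5-[(Z)-2-methylbut-2-enoyloxy]-6-isopropyl-2-oxocyclohex-3-en-1-yl (2R,3R)-2,3-dimethyloxirane-2-carboxylate | C/C=C(/C)C(=O)O[C@@H]1C=C(Br)C(=O)[C@@H](OC(=O)[C@]2(C)O[C@@H]2C)[C@@H]1C(C)C | intermediate
21 | CNP0293054.1 | C/C=C(/C)C(=O)O[C@@H]1C=C(CO)C(=O)[C@@H](OC(=O)[C@]2(C)O[C@@H]2C)[C@@H]1C(C)C | target

## Step count and risks

Total step count: 15. Longest linear sequence: 12 steps (steps 1–8 and 12–15).

**Step 6.**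
- What may go wrong: carbene transfer may be slow because two allylic C–O bonds deactivate the alkene. Ionisation of the oxygen-flanked cyclopropane may be sluggish. Regiocontrol may leak through external capture at the terminus next to the silyl ether. The silyl group may be lost under Lewis-acidic conditions.
- Fallback: it sets out from 7 and comes back to the route at 11. It replaces the acetate tether by a base-stable and more nucleophilic carbamate tether and isolates the cyclopropane. Methanolysis of 7 (K2CO3, MeOH) gives the free cyclopentenol F1. NaH and Me2NCOCl convert it into the N,N-dimethylcarbamate F2. This tolerates phase-transfer dibromocarbene addition (CHBr3, 50 % NaOH, BnEt3NCl) and gives the dibromocyclopropyl carbamate F3. AgOTf in MeNO2 opens the ring, the carbamate oxygen captures the adjacent allyl terminus, and aqueous work-up of the iminium carbonate gives the cis-fused cyclic carbonate F4. K2CO3 in MeOH then gives 11.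

**Step 15.**
- What may go wrong: Pd(0) may ionise the allylic angelate in competition with the coupling. Transfer of the hydroxymethyl group from tin may be slow. Protodebromination may occur.
- Fallback: it sets out from 17 and comes back at 21. The C–C bond is made before any allylic ester is present. Stille coupling of 17 with Bu3SnCH2OH (Pd(PPh3)4, dioxane, 90 °C) gives the silyl-protected hydroxymethyl enone F5. HF·pyridine gives the diol F6. TESCl and imidazole at −78 °C silylate only the primary hydroxyl to give the triethylsilyl ether F7. The mixed-anhydride angeloylation of step 14 gives the angelate F8. HF·pyridine at 0 °C then releases 21.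

**Step 4.**
- What may go wrong: the enzyme may discriminate poorly between the enantiomers, or it may acylate the hydroxyl cis to isopropyl.
- Fallback: it sets out from 4 and comes back at 6. It replaces resolution by reagent-controlled reduction of an achiral precursor. MnO2 oxidation of racemic 4 gives the achiral 2-isopropylcyclopent-4-ene-1,3-dione F9. Twofold CBS reduction follows ((S)-Me-CBS, BH3·SMe2, the branched sp3 carbon acting as the large group). It should give the (1R,3R)-diol F10, with statistical enantiomeric enrichment and a separable meso cis-diol as the sink. AcCl and 2,4,6-collidine at −78 °C then acetylate the less hindered hydroxyl to give 6.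

## Further compounds

F1 | step 6 | (1R,4R,5S)-4-(tert-butyldimethylsilyloxy)-5-isopropylcyclopent-2-en-1-ol | CC(C)(C)[Si](C)(C)O[C@@H]1C=C[C@@H](O)[C@@H]1C(C)C
F2 | step 6 | (1R,4R,5S)-4-(tert-butyldimethylsilyloxy)-5-isopropylcyclopent-2-en-1-yl dimethylcarbamate | CC(C)(C)[Si](C)(C)O[C@@H]1C=C[C@@H](OC(=O)N(C)C)[C@@H]1C(C)C
F3 | step 6 | (1R,2S,3S,4S,5S)-6,6-dibromo-4-(tert-butyldimethylsilyloxy)-3-isopropylbicyclo[3.1.0]hexan-2-yl dimethylcarbamate | CC(C)(C)[Si](C)(C)O[C@@H]1[C@@H]2[C@@H](C2(Br)Br)[C@@H](OC(=O)N(C)C)[C@@H]1C(C)C
F4 | step 6 | cis-fused cyclic carbonate of diol 11 | CC(C)(C)[Si](C)(C)O[C@@H]1C=C(Br)[C@H]2OC(=O)O[C@H]2[C@@H]1C(C)C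
F5 | step 15 | 5-(tert-butyldimethylsilyloxy)-3-(hydroxymethyl)-6-isopropyl-2-oxocyclohex-3-en-1-yl (2R,3R)-2,3-dimethyloxirane-2-carboxylate (ring configuration as in 17) | CC(C)(C)[Si](C)(C)O[C@@H]1C=C(CO)C(=O)[C@@H](OC(=O)[C@]2(C)O[C@@H]2C)[C@@H]1C(C)C
F6 | step 15 | 5-hydroxy-3-(hydroxymethyl)-6-isopropyl-2-oxocyclohex-3-en-1-yl (2R,3R)-2,3-dimethyloxirane-2-carboxylate (ring configuration as in 18) | O[C@@H]1C=C(CO)C(=O)[C@@H](OC(=O)[C@]2(C)O[C@@H]2C)[C@@H]1C(C)C
F7 | step 15 | primary triethylsilyl ether of F6 | O[C@@H]1C=C(CO[Si](CC)(CC)CC)C(=O)[C@@H](OC(=O)[C@]2(C)O[C@@H]2C)[C@@H]1C(C)C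
F8 | step 15 | primary triethylsilyl ether of the target | C/C=C(/C)C(=O)O[C@@H]1C=C(CO[Si](CC)(CC)CC)C(=O)[C@@H](OC(=O)[C@]2(C)O[C@@H]2C)[C@@H]1C(C)C
F9 | step 4 | 2-isopropylcyclopent-4-ene-1,3-dione | CC(C)C1C(=O)C=CC1=O
F10 | step 4 | (1R,3R)-2-isopropylcyclopent-4-ene-1,3-diol | O[C@@H]1C=C[C@@H](O)C1C(C)C
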